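**Plan**

Ring A is numbered C1 (quinone methide carbon), C2 (ring D, the 2,4-dihydroxyphenyl group), C3-H, C4-H, C5 (CH2OH), C6 (ethynyl arm ending in ring C). Rings B and E sit on the methide carbon.
Cuts, in retrosynthetic order: the methide C=C goes back to a protected triaryl carbinol. The C1–carbinol and C2–C1' (ring D) bonds go back together to a C1–C2 aryne made from C2–F and C1–H. The alkyne goes back to a diaryl ketone with one carbon fewer, and the ketone–ring C bond to an aryllithium and a lactone.
Enabling feature: the sp carbon on C6 and the CH2OH on C5 are ortho neighbours on ring A, which is the carbonyl carbon/OCH2 pattern of a phthalide. 6-Fluorophthalide therefore already holds ring A, the C5–CH2O unit, the carbon bound to C6 and, para to the CH2O carbon, a leaving group on C2.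
Forward: no ring is built, since all five six-membered rings are bought. Ring C is joined to ring A by lactone opening, one carbon is inserted to give the alkyne, ring D and then rings B and E are attached in one aryne operation, and acid unveils the quinone methide.
Stereochemistry: the target has no stereocentre, and its exocyclic C=C ends in a symmetrical cyclohexadienone, so nothing has to be controlled.

Key step: step 4

Assumption: the target is taken as the open para-quinone methide drawn, with no defined axial chirality. 6-Fluorophthalide and trimethylsilyldiazomethane (hexane solution) are taken as catalogue chemicals.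

**Step 1**
Reactants: 1 4-bromophenol
Product: 2 1-bromo-4-(methoxymethoxy)benzene
Conditions: MOMCl, i-Pr2NEt, CH2Cl2, 0 °C → rt
Reagents that add atoms: chloromethyl methyl ether (MOMCl), COCCl
Why: O-alkylation of a phenol with an alpha-chloro ether (MOM protection) gives an acetal that tolerates every organolithium step ahead and falls in aqueous acid at the end.

**Step 2**
Reactants: 2 1-bromo-4-(methoxymethoxy)benzene; 3 6-fluorophthalide
Product: 6 [5-fluoro-2-(hydroxymethyl)phenyl][4-(methoxymethoxy)phenyl]methanone, via 4-(methoxymethoxy)phenyllithium 4 (not isolated), via cyclic lithium hemiketal 5 (not isolated)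
Conditions: 2, n-BuLi, THF, −78 °C; cannulated into 3, THF, −78 °C; sat. aq NH4Cl at −78 °C
Reagents that add atoms: none
Why: Bromine–lithium exchange and 1,2-addition of the aryllithium to the lactone carbonyl give hemiketal 5, which persists at −78 °C and so holds back a second addition, and the buffered quench opens it to the 2-(hydroxymethyl)benzophenone without acid that would dehydrate it to an isobenzofuran.

**Step 3**
Reactants: 6 [5-fluoro-2-(hydroxymethyl)phenyl][4-(methoxymethoxy)phenyl]methanone
Product: 7 [2-({[tert-butyl(dimethyl)silyl]oxy}methyl)-5-fluorophenyl][4-(methoxymethoxy)phenyl]methanone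
Conditions: TBSCl, imidazole, CH2Cl2, 0 °C → rt
Reagents that add atoms: tert-butyldimethylsilyl chloride (TBSCl), CC(C)(C)[Si](C)(C)Cl
Why: Imidazole-promoted silylation takes the primary alcohol of the open form far faster than the tertiary hydroxyl of the lactol tautomer, so the equilibrium drains into the keto silyl ether.

**Step 4**
Reactants: 7 [2-({[tert-butyl(dimethyl)silyl]oxy}methyl)-5-fluorophenyl][4-(methoxymethoxy)phenyl]methanone; 8 trimethylsilyldiazomethane
Product: 13 tert-butyl[(4-fluoro-2-{[4-(methoxymethoxy)phenyl]ethynyl}benzyl)oxy]dimethylsilane, via lithiated trimethylsilyldiazomethane 9 (not isolated), via lithium alkoxide adduct 10 (not isolated), via diazoalkene 11 (not isolated), via alkylidene carbene 12 (not isolated)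
Conditions: 8, n-BuLi, THF, −78 °C; then 7, −78 °C → rt, then reflux; H2O
Reagents that add atoms: trimethylsilyldiazomethane 8, C[Si](C)(C)C=[N+]=[N-] (delivers its diazo carbon)
Why: The carbanion 9 adds to the carbonyl group of 7, alkoxide 10 loses Me3SiOLi in a Peterson-type elimination, diazoalkene 11 expels N2, and in the alkylidene carbene 12 an aryl group shifts from the former ketone carbon to the new carbon, which creates the triple bond and the second aryl–alkyne bond at once. This is the Colvin rearrangement in its lithiated trimethylsilyldiazomethane form, a reaction established for benzophenone-type ketones as a route to diarylalkynes. No ring closes and no lasting stereocentre arises, the stereocentre of 10 being erased in the elimination. Regiochemistry of migration is no issue, because a shift of ring C (the more electron-rich and so the likelier migrant, which leaves the old lactone carbon on C6) and a shift of ring A end in the same alkyne 13. The selectivity needed is rearrangement in preference to 1,5 C–H insertion into the neighbouring OCH2 group or attack on its oxygen, and it is secured by the very low barrier of aryl migration in a diaryl alkylidene carbene and by the bulk of the TBS group around that CH2O unit. Ketone 7 has no enolisable hydrogen and 9 is too weak a base to metalate the fluoroarene, so C–F, MOM and TBS pass through unchanged.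

**Step 5**
Reactants: 14 4-bromoresorcinol
Product: 15 1-bromo-2,4-bis(methoxymethoxy)benzene
Conditions: MOMCl, i-Pr2NEt, CH2Cl2, 0 °C → rt
Reagents that add atoms: chloromethyl methyl ether (MOMCl), COCCl
Why: Double MOM protection of the two phenols by O-alkylation masks the acidic protons of ring D and places a lithium-coordinating acetal ortho to the future carbanion.

**Step 6**
Reactants: 16 4,4'-dihydroxybenzophenone
Product: 17 bis[4-(methoxymethoxy)phenyl]methanone
Conditions: MOMCl, i-Pr2NEt, DMF, 0 °C → rt
Reagents that add atoms: chloromethyl methyl ether (MOMCl), COCCl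
Why: The same phenol O-alkylation (MOM protection) removes the acidic protons, so the ketone can act purely as an electrophile towards an aryllithium.

**Step 7**
Reactants: 13 tert-butyl[(4-fluoro-2-{[4-(methoxymethoxy)phenyl]ethynyl}benzyl)oxy]dimethylsilane; 15 1-bromo-2,4-bis(methoxymethoxy)benzene; 17 bis[4-(methoxymethoxy)phenyl]methanone
Product: 22 [4-({[tert-butyl(dimethyl)silyl]oxy}methyl)-2',4'-bis(methoxymethoxy)-3-{[4-(methoxymethoxy)phenyl]ethynyl}biphenyl-2-yl]bis[4-(methoxymethoxy)phenyl]methanol, via 2,4-bis(methoxymethoxy)phenyllithium 18 (not isolated), via C1-lithiated fluoroarene 19 (not isolated), via C1–C2 aryne 20 (not isolated), via 2-lithiobiaryl 21 (not isolated)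
Conditions: 15, t-BuLi (2 equiv per Br), THF, −78 °C; separately 13, lithium 2,2,6,6-tetramethylpiperidide (LiTMP, from the amine and n-BuLi, 1.05 equiv), THF, −78 °C; 18 (3 equiv) cannulated in, −78 → −20 °C; recooled to −78 °C, 17 (3.5 equiv), → 0 °C; sat. aq NH4Cl
Reagents that add atoms: none
Why: Ortho-metalation takes C1–H, the most acidic ring proton because it lies between fluorine and the sp-carbon substituent; loss of LiF on warming gives aryne 20, aryllithium 18 adds at C2 (the terminus remote from the alkynyl group, favoured by the inductive polarisation of a 3-substituted aryne and by steric approach) so that the charge lands on C1, and 2-lithiobiaryl 21 is caught by ketone 17 in a 1,2-addition, which together is the classical fluoroarene–aryllithium aryne arylation with carbonyl trapping.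

**Step 8**
Reactants: 22 [4-({[tert-butyl(dimethyl)silyl]oxy}methyl)-2',4'-bis(methoxymethoxy)-3-{[4-(methoxymethoxy)phenyl]ethynyl}biphenyl-2-yl]bis[4-(methoxymethoxy)phenyl]methanol
Product: 24 Selaginellin F, via free heptahydroxy carbinol 23 (not isolated)
Conditions: 3 M aq HCl, THF, 45 °C; then rapid neutralisation with aq NaHCO3 at 0 °C
Reagents that add atoms: none
Why: Acid hydrolysis of the five aryl MOM acetals and the primary TBS ether frees 23, whose carbinol carbon, flanked by two para-hydroxyphenyl rings, ionises and on neutralisation should lose a phenolic proton faster than an oxygen nucleophile can add, the usual fuchsone-type dehydration to a para-quinone methide.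

**Compound list**

1 | 4-bromophenol | Oc1ccc(Br)cc1 | starting material
2 | 1-bromo-4-(methoxymethoxy)benzene | COCOc1ccc(Br)cc1 | intermediate
3 | 6-fluorophthalide (6-fluoro-2-benzofuran-1(3H)-one) | O=C1OCc2ccc(F)cc21 | starting material
4 | [4-(methoxymethoxy)phenyl]lithium | [Li]c1ccc(OCOC)cc1 | intermediate
5 | lithium 6-fluoro-1-[4-(methoxymethoxy)phenyl]-1,3-dihydro-2-benzofuran-1-olate (racemic, transient) | [Li]OC1(c2ccc(OCOC)cc2)OCc2ccc(F)cc21 | intermediate
6 | [5-fluoro-2-(hydroxymethyl)phenyl][4-(methoxymethoxy)phenyl]methanone | O=C(c1ccc(OCOC)cc1)c1cc(F)ccc1CO | intermediate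
7 | [2-({[tert-butyl(dimethyl)silyl]oxy}methyl)-5-fluorophenyl][4-(methoxymethoxy)phenyl]methanone | O=C(c1ccc(OCOC)cc1)c1cc(F)ccc1CO[Si](C)(C)C(C)(C)C | intermediate
8 | trimethylsilyldiazomethane | C[Si](C)(C)C=[N+]=[N-] | starting material
9 | [diazo(trimethylsilyl)methyl]lithium | C[Si](C)(C)C([Li])=[N+]=[N-] | intermediate
10 | lithium 1-[2-({[tert-butyl(dimethyl)silyl]oxy}methyl)-5-fluorophenyl]-2-diazo-1-[4-(methoxymethoxy)phenyl]-2-(trimethylsilyl)ethan-1-olate (racemic, transient) | [Li]OC(c1ccc(OCOC)cc1)(c1cc(F)ccc1CO[Si](C)(C)C(C)(C)C)C(=[N+]=[N-])[Si](C)(C)C | intermediate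
11 | tert-butyl[(2-{2-diazo-1-[4-(methoxymethoxy)phenyl]ethenyl}-4-fluorobenzyl)oxy]dimethylsilane | [N-]=[N+]=C=C(c1ccc(OCOC)cc1)c1cc(F)ccc1CO[Si](C)(C)C(C)(C)C | intermediate
12 | 2-[2-({[tert-butyl(dimethyl)silyl]oxy}methyl)-5-fluorophenyl]-2-[4-(methoxymethoxy)phenyl]ethenylidene (alkylidene carbene) | [C]=C(c1ccc(OCOC)cc1)c1cc(F)ccc1CO[Si](C)(C)C(C)(C)C | intermediate
13 | tert-butyl[(4-fluoro-2-{[4-(methoxymethoxy)phenyl]ethynyl}benzyl)oxy]dimethylsilane | Fc1ccc(CO[Si](C)(C)C(C)(C)C)c(C#Cc2ccc(OCOC)cc2)c1 | intermediate
14 | 4-bromoresorcinol (4-bromobenzene-1,3-diol) | Oc1ccc(Br)c(O)c1 | starting material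
15 | 1-bromo-2,4-bis(methoxymethoxy)benzene | COCOc1ccc(Br)c(OCOC)c1 | intermediate
16 | 4,4'-dihydroxybenzophenone | O=C(c1ccc(O)cc1)c1ccc(O)cc1 | starting material
17 | bis[4-(methoxymethoxy)phenyl]methanone | O=C(c1ccc(OCOC)cc1)c1ccc(OCOC)cc1 | intermediate
18 | [2,4-bis(methoxymethoxy)phenyl]lithium | [Li]c1ccc(OCOC)cc1OCOC | intermediate
19 | [3-({[tert-butyl(dimethyl)silyl]oxy}methyl)-6-fluoro-2-{[4-(methoxymethoxy)phenyl]ethynyl}phenyl]lithium | Fc1ccc(CO[Si](C)(C)C(C)(C)C)c(C#Cc2ccc(OCOC)cc2)c1[Li] | intermediate
20 | tert-butyl[(3,4-didehydro-2-{[4-(methoxymethoxy)phenyl]ethynyl}benzyl)oxy]dimethylsilane (aryne) | C1#CC=CC(CO[Si](C)(C)C(C)(C)C)=C1C#Cc1ccc(OCOC)cc1 | intermediate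
21 | [4-({[tert-butyl(dimethyl)silyl]oxy}methyl)-2',4'-bis(methoxymethoxy)-3-{[4-(methoxymethoxy)phenyl]ethynyl}biphenyl-2-yl]lithium | [Li]c1c(-c2ccc(OCOC)cc2OCOC)ccc(CO[Si](C)(C)C(C)(C)C)c1C#Cc1ccc(OCOC)cc1 | intermediate
22 | [4-({[tert-butyl(dimethyl)silyl]oxy}methyl)-2',4'-bis(methoxymethoxy)-3-{[4-(methoxymethoxy)phenyl]ethynyl}biphenyl-2-yl]bis[4-(methoxymethoxy)phenyl]methanol | OC(c1ccc(OCOC)cc1)(c1ccc(OCOC)cc1)c1c(-c2ccc(OCOC)cc2OCOC)ccc(CO[Si](C)(C)C(C)(C)C)c1C#Cc1ccc(OCOC)cc1 | intermediate
23 | 2-[hydroxybis(4-hydroxyphenyl)methyl]-4-(hydroxymethyl)-3-[(4-hydroxyphenyl)ethynyl]biphenyl-2',4'-diol | OC(c1ccc(O)cc1)(c1ccc(O)cc1)c1c(-c2ccc(O)cc2O)ccc(CO)c1C#Cc1ccc(O)cc1 | intermediate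
24 | Selaginellin F, 4-{[2',4'-dihydroxy-4-(hydroxymethyl)-3-[(4-hydroxyphenyl)ethynyl]biphenyl-2-yl](4-hydroxyphenyl)methylidene}cyclohexa-2,5-dien-1-one | O=C1C=CC(=C(c2ccc(O)cc2)c2c(-c3ccc(O)cc3O)ccc(CO)c2C#Cc2ccc(O)cc2)C=C1 | target

**Step count**

Total step count: 8. Longest linear sequence: 6 (steps 1, 2, 3, 4, 7, 8).

**Steps most likely to fail**

**1. Step 7.** Four events must follow one another cleanly in one flask, and each can go astray:
- Metalation could stray to C3–H.
- The aryne could be consumed by the amide base or by self-reaction.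
- The aryllithium could add to the wrong aryne terminus.
- The crowded 2-lithiobiaryl could pick up a proton before it reaches the ketone.

The fallback sets out from 13, returns at 22 and gives up the aryne. Compound 13 is metalated as before to 19, which is quenched cold with CO2. This gives 3-({[tert-butyl(dimethyl)silyl]oxy}methyl)-6-fluoro-2-{[4-(methoxymethoxy)phenyl]ethynyl}benzoic acid F1, so the site of metalation is checked on an isolable compound. A little over two equivalents of 18 then replace the fluoride ortho to the lithium carboxylate by addition–elimination. This is the carboxylate-assisted SNAr known for unprotected 2-fluorobenzoic acids and aryllithiums, and it fixes ring D on C2 in 4-({[tert-butyl(dimethyl)silyl]oxy}methyl)-2',4'-bis(methoxymethoxy)-3-{[4-(methoxymethoxy)phenyl]ethynyl}biphenyl-2-carboxylic acid F2. MeI and K2CO3 in DMF give the corresponding methyl biphenyl-2-carboxylate F3. An excess of aryllithium 4 adds twice, by way of the biphenyl-2-yl 4-(methoxymethoxy)phenyl ketone F4, which is not isolated, to give carbinol 22.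

**2. Step 8.** Cleaving five acetals needs a long exposure to Brønsted acid. During that time the ortho oxygen of ring D could close onto the cationic carbon. Water or the C5 CH2OH could also add to the protonated, electron-rich alkyne.

The fallback sets out from 22, returns at 24 and avoids protic acid by separating the two kinds of deprotection. TMSOTf with 2,2'-bipyridyl in CH2Cl2 at 0 °C, followed by water, removes aromatic MOM ethers under buffered, non-protic conditions that leave an alkyl TBS ether alone. The freed para-hydroxy carbinol should lose water on work-up to give the silyl-protected quinone methide 4-{[4-({[tert-butyl(dimethyl)silyl]oxy}methyl)-2',4'-dihydroxy-3-[(4-hydroxyphenyl)ethynyl]biphenyl-2-yl](4-hydroxyphenyl)methylidene}cyclohexa-2,5-dien-1-one F5. HF·pyridine in THF/pyridine at 0 °C then frees the CH2OH and gives 24.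

**3. Step 4.** The bulky silyl diazomethyl anion may add only sluggishly to an ortho-substituted, electron-rich diaryl ketone. A free carbene might also be diverted into the neighbouring OCH2 group.

The fallback sets out from 7 and returns at 13. It keeps the one-carbon homologation but replaces the free carbene by a carbenoid. Diethyl (dichloromethyl)phosphonate is deprotonated with lithium diisopropylamide in THF at −78 °C and converts 7 in a Horner–Wadsworth–Emmons olefination, under basic conditions that spare TBS and MOM. The product is tert-butyl[(2-{2,2-dichloro-1-[4-(methoxymethoxy)phenyl]ethenyl}-4-fluorobenzyl)oxy]dimethylsilane F6. With n-BuLi in THF at −78 °C, chlorine–lithium exchange gives the 1-chloro-1-lithioalkene carbenoid F7 (either geometry). On warming it should undergo the Fritsch–Buttenberg–Wiechell rearrangement, aryl migration concerted with loss of LiCl, to alkyne 13.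

**Further compounds**

F1 | step 7 | 3-({[tert-butyl(dimethyl)silyl]oxy}methyl)-6-fluoro-2-{[4-(methoxymethoxy)phenyl]ethynyl}benzoic acid | OC(=O)c1c(F)ccc(CO[Si](C)(C)C(C)(C)C)c1C#Cc1ccc(OCOC)cc1
F2 | step 7 | 4-({[tert-butyl(dimethyl)silyl]oxy}methyl)-2',4'-bis(methoxymethoxy)-3-{[4-(methoxymethoxy)phenyl]ethynyl}biphenyl-2-carboxylic acid | OC(=O)c1c(-c2ccc(OCOC)cc2OCOC)ccc(CO[Si](C)(C)C(C)(C)C)c1C#Cc1ccc(OCOC)cc1
F3 | step 7 | methyl 4-({[tert-butyl(dimethyl)silyl]oxy}methyl)-2',4'-bis(methoxymethoxy)-3-{[4-(methoxymethoxy)phenyl]ethynyl}biphenyl-2-carboxylate | COC(=O)c1c(-c2ccc(OCOC)cc2OCOC)ccc(CO[Si](C)(C)C(C)(C)C)c1C#Cc1ccc(OCOC)cc1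
F4 | step 7 | [4-({[tert-butyl(dimethyl)silyl]oxy}methyl)-2',4'-bis(methoxymethoxy)-3-{[4-(methoxymethoxy)phenyl]ethynyl}biphenyl-2-yl][4-(methoxymethoxy)phenyl]methanone | O=C(c1ccc(OCOC)cc1)c1c(-c2ccc(OCOC)cc2OCOC)ccc(CO[Si](C)(C)C(C)(C)C)c1C#Cc1ccc(OCOC)cc1
F5 | step 8 | 4-{[4-({[tert-butyl(dimethyl)silyl]oxy}methyl)-2',4'-dihydroxy-3-[(4-hydroxyphenyl)ethynyl]biphenyl-2-yl](4-hydroxyphenyl)methylidene}cyclohexa-2,5-dien-1-one | O=C1C=CC(=C(c2ccc(O)cc2)c2c(-c3ccc(O)cc3O)ccc(CO[Si](C)(C)C(C)(C)C)c2C#Cc2ccc(O)cc2)C=C1
F6 | step 4 | tert-butyl[(2-{2,2-dichloro-1-[4-(methoxymethoxy)phenyl]ethenyl}-4-fluorobenzyl)oxy]dimethylsilane | ClC(Cl)=C(c1ccc(OCOC)cc1)c1cc(F)ccc1CO[Si](C)(C)C(C)(C)C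
F7 | step 4 | {2-[2-({[tert-butyl(dimethyl)silyl]oxy}methyl)-5-fluorophenyl]-1-chloro-2-[4-(methoxymethoxy)phenyl]ethenyl}lithium (either geometry) | [Li]C(Cl)=C(c1ccc(OCOC)cc1)c1cc(F)ccc1CO[Si](C)(C)C(C)(C)C
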